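**Strategy**

The isoflavone is cut at its C4 carbonyl. C4 is bonded only to C4a of ring A and to C3, which carries ring B, so carbon monoxide can supply C4 between a ring A aryl iodide and a 1-arylvinylboronate that brings C2, C3 and ring B. One palladium-catalysed carbonylative coupling forms C4a–C4 and C4–C3 and delivers the whole C15 skeleton as an α-aryl enone; ring C is closed later. The partners are 2-iodo-1,3,5-tris(methoxymethoxy)benzene and a pinacol 1-arylvinylboronate carrying the MOM-protected phenol, two methoxy groups and the prenyl chain. Afterwards C2 is raised to the aldehyde level before acid frees the phenols, so no late dehydrogenation is needed.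

Key step: step 10

Remark: ArB stands for 2,4-dimethoxy-6-(methoxymethoxy)-3-(3-methylbut-2-en-1-yl)phenyl; compounds 19–22, F3 and F4 carry stereocentres, are expected as racemates (22 as a diastereomer mixture) and lose them before the achiral target; 21 is drawn as the keto-aldehyde although its hydrogen-bonded enol should predominate.

**Route**

Step 1
Reactants: 1 3,5-dimethoxyphenol
Product: 2 (3,5-dimethoxyphenoxy)tri(propan-2-yl)silane
Conditions: i-Pr3SiCl, imidazole, DMF, rt
Reagents that add atoms: chlorotriisopropylsilane, CC(C)[Si](Cl)(C(C)C)C(C)C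
Why: Imidazole-mediated O-silylation of a phenol is routine, and the bulky, weakly coordinating silyl ether is chosen so that the next metalation avoids the positions beside it.

Step 2
Reactants: 2 (3,5-dimethoxyphenoxy)tri(propan-2-yl)silane, 3 1-bromo-3-methylbut-2-ene
Product: 5 [3,5-dimethoxy-4-(3-methylbut-2-en-1-yl)phenoxy]tri(propan-2-yl)silane, via aryllithium 4 (not isolated)
Conditions: n-BuLi, TMEDA, THF, 0 °C; then 3, −78 °C → rt
Reagents that add atoms: none
Why: Directed ortho-metalation should occur at the carbon flanked by both methoxy groups, since they coordinate lithium together while the silyl ether is a poor and crowded director, and the aryllithium is then alkylated at the primary carbon of the allylic bromide in an SN2 reaction.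

Step 3
Reactants: 5 [3,5-dimethoxy-4-(3-methylbut-2-en-1-yl)phenoxy]tri(propan-2-yl)silane
Product: 6 3,5-dimethoxy-4-(3-methylbut-2-en-1-yl)phenol
Conditions: Bu4NF, AcOH, THF, rt
Reagents that add atoms: none
Why: Fluoride-induced desilylation of the aryl silyl ether, buffered with acetic acid, should release the phenol without touching the prenyl alkene or the methyl ethers.

Step 4
Reactants: 6 3,5-dimethoxy-4-(3-methylbut-2-en-1-yl)phenol
Product: 8 6-hydroxy-2,4-dimethoxy-3-(3-methylbut-2-en-1-yl)benzaldehyde, via hydroxymethylphenol 7 (not isolated)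
Conditions: MgCl2, Et3N, (CH2O)n, MeCN, reflux
Reagents that add atoms: paraformaldehyde (reacts as formaldehyde), C=O
Why: In this Casnati–Skattebøl ortho-formylation the magnesium phenoxide delivers formaldehyde only to an ortho carbon (the two are equivalent by symmetry and the para carbon is blocked by the prenyl group), and the benzylic alkoxide is oxidised in the flask by hydride transfer to a second formaldehyde.

Step 5
Reactants: 8 6-hydroxy-2,4-dimethoxy-3-(3-methylbut-2-en-1-yl)benzaldehyde
Product: 9 2,4-dimethoxy-6-(methoxymethoxy)-3-(3-methylbut-2-en-1-yl)benzaldehyde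
Conditions: MOMCl, i-Pr2NEt, CH2Cl2, 0 °C → rt
Reagents that add atoms: chloromethyl methyl ether, COCCl
Why: O-Alkylation of the phenol with the reactive α-chloro ether (Williamson-type) gives a MOM acetal that should survive the basic, organometallic and palladium steps and fall in the final acid step.

Step 6
Reactants: 9 2,4-dimethoxy-6-(methoxymethoxy)-3-(3-methylbut-2-en-1-yl)benzaldehyde
Product: 10 2-ethynyl-3,5-dimethoxy-1-(methoxymethoxy)-4-(3-methylbut-2-en-1-yl)benzene
Conditions: dimethyl (1-diazo-2-oxopropyl)phosphonate, K2CO3, MeOH, rt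
Reagents that add atoms: dimethyl (1-diazo-2-oxopropyl)phosphonate, COP(=O)(OC)C(=[N+]=[N-])C(C)=O
Why: The Seyferth–Gilbert homologation in its Ohira–Bestmann form converts a non-enolisable aryl aldehyde into the terminal alkyne under mild carbonate conditions that leave the MOM ether and the prenyl group alone.

Step 7
Reactants: 10 2-ethynyl-3,5-dimethoxy-1-(methoxymethoxy)-4-(3-methylbut-2-en-1-yl)benzene
Product: 12 4,4,5,5-tetramethyl-2-(1-ArB-ethenyl)-1,3,2-dioxaborolane, via vinylalane 11 (not isolated)
Conditions: NiCl2(dppp) (3 mol %), i-Bu2AlH, THF, 0 °C → rt; then MeOBpin, 0 °C → rt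
Reagents that add atoms: 2-methoxy-4,4,5,5-tetramethyl-1,3,2-dioxaborolane, COB1OC(C)(C)C(C)(C)O1
Why: Nickel-catalysed hydroalumination of terminal aryl alkynes with the dppp ligand places aluminium on the internal carbon (α-selective hydrometalation), and aluminium-to-boron exchange with the methoxyboronate should fix that regiochemistry in the 1-arylvinylboronate.

Step 8
Reactants: 13 benzene-1,3,5-triol (phloroglucinol)
Product: 14 1,3,5-tris(methoxymethoxy)benzene
Conditions: MOMCl, i-Pr2NEt, CH2Cl2/DMF, 0 °C → rt
Reagents that add atoms: chloromethyl methyl ether, COCCl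
Why: Threefold O-alkylation with the hard α-chloro ether electrophile under amine base should give the tris-acetal and avoid C-alkylation of the phloroglucinol ring.

Step 9
Reactants: 14 1,3,5-tris(methoxymethoxy)benzene
Product: 15 2-iodo-1,3,5-tris(methoxymethoxy)benzene
Conditions: NIS, MeCN, 0 °C → rt, dark
Reagents that add atoms: N-iodosuccinimide, O=C1CCC(=O)N1I
Why: Electrophilic aromatic iodination of the strongly activated, threefold-symmetric arene (all free positions equivalent) should stop at the mono-iodide under neutral conditions that spare the acid-labile acetals.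

Step 10
Reactants: 15 2-iodo-1,3,5-tris(methoxymethoxy)benzene, 16 carbon monoxide, 12 4,4,5,5-tetramethyl-2-(1-ArB-ethenyl)-1,3,2-dioxaborolane
Product: 17 2-ArB-1-[2,4,6-tris(methoxymethoxy)phenyl]prop-2-en-1-one
Conditions: Pd(OAc)2 (5 mol %), P(1-Ad)2(n-Bu) (10 mol %), K3PO4, toluene/H2O (10:1), CO (5 bar), 80 °C
Reagents that add atoms: none
Why: Oxidative addition of the C–I bond of 15 to a zerovalent palladium–phosphine species gives an arylpalladium iodide, and carbon monoxide inserts into its Pd–C bond to form an aroyl complex of divalent palladium, which creates the C4a–C4 bond. Phosphate-assisted transfer of the 1-arylvinyl group from boron to palladium and reductive elimination then form the C4–C3 bond and release enone 17 with regeneration of the catalyst. The closest known reaction type is the carbonylative Suzuki–Miyaura coupling of aryl iodides with alkenylboron reagents to aryl vinyl ketones. No ring is closed and no stereocentre is created. The selectivity needed is ketone formation over direct aryl–vinyl coupling: the two MOM ethers ortho to palladium hinder boron-to-palladium transfer at the aryl stage but not CO insertion, which moves the metal one atom away from the congestion, and the CO pressure reinforces this bias. The acetals and the prenyl alkene should be inert to the mildly basic two-phase medium.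

Step 11
Reactants: 17 2-ArB-1-[2,4,6-tris(methoxymethoxy)phenyl]prop-2-en-1-one, 18 bis(pinacolato)diboron
Product: 20 racemic 3-hydroxy-2-ArB-1-[2,4,6-tris(methoxymethoxy)phenyl]propan-1-one, via boryl ketone 19 (not isolated)
Conditions: CuCl (5 mol %), Xantphos (5 mol %), NaOt-Bu (10 mol %), MeOH, THF, rt; then NaBO3·4H2O, THF/H2O, rt
Reagents that add atoms: sodium perborate (NaBO3·4H2O, supplies the hydroxyl oxygen; peroxoborate salt shown), [Na+].[Na+].O[B-]1(O)OO[B-](O)(O)OO1
Why: Copper-catalysed conjugate borylation puts boron on the unhindered terminal CH2 of the enone and leaves the isolated trisubstituted prenyl alkene alone, mild perborate oxidation of the C–B bond gives the primary alcohol, and the new stereocentre at the α-carbon (later C3) arises as a racemate by unselective protonation of the enolate and is erased in step 13.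

Step 12
Reactants: 20 racemic 3-hydroxy-2-ArB-1-[2,4,6-tris(methoxymethoxy)phenyl]propan-1-one
Product: 21 2-ArB-3-oxo-3-[2,4,6-tris(methoxymethoxy)phenyl]propanal
Conditions: Dess–Martin periodinane, CH2Cl2, 0 °C → rt
Reagents that add atoms: none
Why: Dess–Martin oxidation of the primary alcohol under neutral, anhydrous conditions, to which the acetals, the prenyl alkene and the fully protected arenes are inert, should give the α-formyl ketone and so bring C2 to the oxidation level of the isoflavone with no free phenol present.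

Step 13
Reactants: 21 2-ArB-3-oxo-3-[2,4,6-tris(methoxymethoxy)phenyl]propanal
Product: 24 5,7-dihydroxy-3-[6-hydroxy-2,4-dimethoxy-3-(3-methylbut-2-en-1-yl)phenyl]-4H-chromen-4-one, via hemiacetal 22 (not isolated), via protected isoflavone 23 (not isolated)
Conditions: HCl (1.25 M in MeOH), 0 °C → rt, then 45 °C
Reagents that add atoms: none
Why: Acid-catalysed acetal exchange with methanol removes the MOM groups, the two beside the ketone being expected to go first, so that a ring A phenol adds to the formyl carbon (6-exo-trig hemiacetal) and loss of water closes ring C as the 4H-chromen-4-one before the ring B phenol is freed, which is the classical cyclodehydration of 2-hydroxyaryl α-formylbenzyl ketones to isoflavones.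

**Compound list**

1 | 3,5-dimethoxyphenol | COc1cc(O)cc(OC)c1 | starting material
2 | (3,5-dimethoxyphenoxy)tri(propan-2-yl)silane | COc1cc(O[Si](C(C)C)(C(C)C)C(C)C)cc(OC)c1 | intermediate
3 | 1-bromo-3-methylbut-2-ene (prenyl bromide) | CC(C)=CCBr | starting material
4 | [2,6-dimethoxy-4-(triisopropylsilyloxy)phenyl]lithium (not isolated) | [Li]c1c(OC)cc(O[Si](C(C)C)(C(C)C)C(C)C)cc1OC | intermediate
5 | [3,5-dimethoxy-4-(3-methylbut-2-en-1-yl)phenoxy]tri(propan-2-yl)silane | COc1cc(O[Si](C(C)C)(C(C)C)C(C)C)cc(OC)c1CC=C(C)C | intermediate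
6 | 3,5-dimethoxy-4-(3-methylbut-2-en-1-yl)phenol | COc1cc(O)cc(OC)c1CC=C(C)C | intermediate
7 | 2-(hydroxymethyl)-3,5-dimethoxy-4-(3-methylbut-2-en-1-yl)phenol, present as its magnesium salt (not isolated) | OCc1c(O)cc(OC)c(CC=C(C)C)c1OC | intermediate
8 | 6-hydroxy-2,4-dimethoxy-3-(3-methylbut-2-en-1-yl)benzaldehyde | O=Cc1c(O)cc(OC)c(CC=C(C)C)c1OC | intermediate
9 | 2,4-dimethoxy-6-(methoxymethoxy)-3-(3-methylbut-2-en-1-yl)benzaldehyde | O=Cc1c(OCOC)cc(OC)c(CC=C(C)C)c1OC | intermediate
10 | 2-ethynyl-3,5-dimethoxy-1-(methoxymethoxy)-4-(3-methylbut-2-en-1-yl)benzene | C#Cc1c(OCOC)cc(OC)c(CC=C(C)C)c1OC | intermediate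
11 | {1-[2,4-dimethoxy-6-(methoxymethoxy)-3-(3-methylbut-2-en-1-yl)phenyl]ethenyl}bis(2-methylpropyl)alumane (not isolated) | C=C([Al](CC(C)C)CC(C)C)c1c(OCOC)cc(OC)c(CC=C(C)C)c1OC | intermediate
12 | 2-{1-[2,4-dimethoxy-6-(methoxymethoxy)-3-(3-methylbut-2-en-1-yl)phenyl]ethenyl}-4,4,5,5-tetramethyl-1,3,2-dioxaborolane | C=C(B1OC(C)(C)C(C)(C)O1)c1c(OCOC)cc(OC)c(CC=C(C)C)c1OC | intermediate
13 | benzene-1,3,5-triol (phloroglucinol) | Oc1cc(O)cc(O)c1 | starting material
14 | 1,3,5-tris(methoxymethoxy)benzene | COCOc1cc(OCOC)cc(OCOC)c1 | intermediate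
15 | 2-iodo-1,3,5-tris(methoxymethoxy)benzene | COCOc1cc(OCOC)c(I)c(OCOC)c1 | intermediate
16 | carbon monoxide | [C-]#[O+] | starting material
17 | 2-[2,4-dimethoxy-6-(methoxymethoxy)-3-(3-methylbut-2-en-1-yl)phenyl]-1-[2,4,6-tris(methoxymethoxy)phenyl]prop-2-en-1-one | COCOc1cc(OCOC)c(C(=O)C(=C)c2c(OCOC)cc(OC)c(CC=C(C)C)c2OC)c(OCOC)c1 | intermediate
18 | bis(pinacolato)diboron | CC1(C)OB(B2OC(C)(C)C(C)(C)O2)OC1(C)C | starting material
19 | racemic 2-[2,4-dimethoxy-6-(methoxymethoxy)-3-(3-methylbut-2-en-1-yl)phenyl]-3-(4,4,5,5-tetramethyl-1,3,2-dioxaborolan-2-yl)-1-[2,4,6-tris(methoxymethoxy)phenyl]propan-1-one (not isolated) | COCOc1cc(OCOC)c(C(=O)C(CB2OC(C)(C)C(C)(C)O2)c2c(OCOC)cc(OC)c(CC=C(C)C)c2OC)c(OCOC)c1 | intermediate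
20 | racemic 2-[2,4-dimethoxy-6-(methoxymethoxy)-3-(3-methylbut-2-en-1-yl)phenyl]-3-hydroxy-1-[2,4,6-tris(methoxymethoxy)phenyl]propan-1-one | COCOc1cc(OCOC)c(C(=O)C(CO)c2c(OCOC)cc(OC)c(CC=C(C)C)c2OC)c(OCOC)c1 | intermediate
21 | 2-[2,4-dimethoxy-6-(methoxymethoxy)-3-(3-methylbut-2-en-1-yl)phenyl]-3-oxo-3-[2,4,6-tris(methoxymethoxy)phenyl]propanal (racemic keto form, mainly enolised) | COCOc1cc(OCOC)c(C(=O)C(C=O)c2c(OCOC)cc(OC)c(CC=C(C)C)c2OC)c(OCOC)c1 | intermediate
22 | 3-[2,4-dimethoxy-6-(methoxymethoxy)-3-(3-methylbut-2-en-1-yl)phenyl]-2-hydroxy-5,7-bis(methoxymethoxy)-2,3-dihydro-4H-chromen-4-one (racemic diastereomer mixture, not isolated) | COCOc1cc(OCOC)c2c(c1)OC(O)C(c1c(OCOC)cc(OC)c(CC=C(C)C)c1OC)C2=O | intermediate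
23 | 3-[2,4-dimethoxy-6-(methoxymethoxy)-3-(3-methylbut-2-en-1-yl)phenyl]-5,7-bis(methoxymethoxy)-4H-chromen-4-one (not isolated) | COCOc1cc(OCOC)c2c(c1)occ(-c1c(OCOC)cc(OC)c(CC=C(C)C)c1OC)c2=O | intermediate
24 | 5,7-dihydroxy-3-[6-hydroxy-2,4-dimethoxy-3-(3-methylbut-2-en-1-yl)phenyl]-4H-chromen-4-one (achiral) | COc1cc(O)c(-c2coc3cc(O)cc(O)c3c2=O)c(OC)c1CC=C(C)C | target

**Step count**

Total: 13 steps. Longest linear sequence: 11 steps (steps 1–7, then 10–13); the ring A branch (steps 8 and 9) joins at step 10.

**Steps most likely to fail**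

1. Step 10. Direct coupling without uptake of CO may compete. Transfer of the congested alkenyl group from boron to the aroylpalladium intermediate may be slow, so that protodeboronation of 12 or hydrolysis of the aroyl complex to the benzoic acid takes over. The enone may also oligomerise under base as it forms. The fallback sets out from vinylalane 11 (made from 10 as in step 7) and from 14 and returns at 17. Quenching 11 with I2 (THF, −78 °C) should give 2-(1-iodoethenyl)-3,5-dimethoxy-1-(methoxymethoxy)-4-(3-methylbut-2-en-1-yl)benzene F1. Lithiation of 14 between two MOM ethers (n-BuLi, THF, 0 °C) and trapping with DMF should give 2,4,6-tris(methoxymethoxy)benzaldehyde F2. Iodine–lithium exchange on F1 (t-BuLi, Et2O, −78 °C) and addition of the vinyllithium to F2 should give racemic 2-ArB-1-[2,4,6-tris(methoxymethoxy)phenyl]prop-2-en-1-ol F3, and oxidation of this allylic alcohol with Dess–Martin periodinane or MnO2 leads to 17.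

2. Step 7. The hydrometalation of this very electron-rich, doubly ortho-substituted aryl alkyne may lose its α-selectivity. The alane may deprotonate the alkyne C–H, a nickel hydride may shift the prenyl double bond, or the aluminium-to-boron exchange at the crowded carbon may stall. The fallback sets out from aldehyde 9 and returns at 12, with the regiochemistry fixed by a ketone carbon. MeMgBr (THF, 0 °C) should give racemic 1-ArB-ethan-1-ol F4, Dess–Martin oxidation 1-ArB-ethan-1-one F5, and KN(SiMe3)2 with PhNTf2 (THF, −78 °C) 1-ArB-ethenyl trifluoromethanesulfonate F6, which is used crude. Miyaura borylation of F6 with 18 (PdCl2(PPh3)2, PPh3, KOPh, toluene, 50 °C) then gives 12.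

3. Step 13. The ring B MOM ether may be lost before ring C has closed, and the freed ring B phenol could then condense with the formyl or keto carbon in a five-membered, benzofuran-forming cyclodehydration. Prolonged acid may also add HCl or methanol across the prenyl double bond. The fallback sets out from 21 and returns at 24. MgBr2·OEt2 (Et2O/CH2Cl2, 0 °C → rt) should cleave by chelation only the two MOM ethers beside the ketone and close ring C, giving 5-hydroxy-7-(methoxymethoxy)-3-ArB-4H-chromen-4-one F7, which is isolated. The two remaining MOM groups are then removed with dilute HCl in MeOH at rt, when the isoflavone ring is already in place.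

Further compounds

F1 | step 10 | 2-(1-iodoethenyl)-3,5-dimethoxy-1-(methoxymethoxy)-4-(3-methylbut-2-en-1-yl)benzene | C=C(I)c1c(OCOC)cc(OC)c(CC=C(C)C)c1OC
F2 | step 10 | 2,4,6-tris(methoxymethoxy)benzaldehyde | O=Cc1c(OCOC)cc(OCOC)cc1OCOC
F3 | step 10 | racemic 2-[2,4-dimethoxy-6-(methoxymethoxy)-3-(3-methylbut-2-en-1-yl)phenyl]-1-[2,4,6-tris(methoxymethoxy)phenyl]prop-2-en-1-ol | COCOc1cc(OCOC)c(C(O)C(=C)c2c(OCOC)cc(OC)c(CC=C(C)C)c2OC)c(OCOC)c1
F4 | step 7 | racemic 1-[2,4-dimethoxy-6-(methoxymethoxy)-3-(3-methylbut-2-en-1-yl)phenyl]ethan-1-ol | CC(O)c1c(OCOC)cc(OC)c(CC=C(C)C)c1OC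
F5 | step 7 | 1-[2,4-dimethoxy-6-(methoxymethoxy)-3-(3-methylbut-2-en-1-yl)phenyl]ethan-1-one | CC(=O)c1c(OCOC)cc(OC)c(CC=C(C)C)c1OC
F6 | step 7 | 1-[2,4-dimethoxy-6-(methoxymethoxy)-3-(3-methylbut-2-en-1-yl)phenyl]ethenyl trifluoromethanesulfonate | C=C(OS(=O)(=O)C(F)(F)F)c1c(OCOC)cc(OC)c(CC=C(C)C)c1OC
F7 | step 13 | 3-[2,4-dimethoxy-6-(methoxymethoxy)-3-(3-methylbut-2-en-1-yl)phenyl]-5-hydroxy-7-(methoxymethoxy)-4H-chromen-4-one | COCOc1cc(O)c2c(c1)occ(-c1c(OCOC)cc(OC)c(CC=C(C)C)c1OC)c2=O
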